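**Plan**
- Retrosynthesis: the four MOM ethers and the C4 carbonyl (carried as C4=CH2) are unmasked last; ring C is then opened at O1–C8a, the one bond of the heterocycle that can be formed without touching any of the four bonds at C2.
- With C4 as an exocyclic methylene, the ring-closing substrate is a homoallylic alcohol and not a β-hydroxy ketone, so it cannot dehydrate or undergo retro-aldol cleavage; the bromide at C8a of ring A sits ortho to that alkene.
- Further cuts: C4–C4a (Suzuki coupling of an aryl iodide with an internal alkenylboronate), C3–C4 (acetylide opening of an epoxide) and the CH2–aryl bond of the benzyl group (aryllithium addition to an aldehyde, then deoxygenation).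
- Forward: the brominated diarylmethane is built first, iodinated on ring A and joined to the side chain at C4a; ring C, the only ring formed, closes by palladium-catalysed aryl C–O coupling.
- Stereochemistry: C2 is the only stereocentre and is bought with (R)-styrene oxide; its C–O bond is never broken, and the (S) descriptor of the later compounds arises only from the changed CIP priorities.

Key step: step 11

Remark: carbinol 4 is racemic and diol 18 is a mixture of C4 epimers; both centres are destroyed in the next operation, so their SMILES carry no descriptor there. 4-Bromo-2,6-dimethoxybenzaldehyde and lithium acetylide–ethylenediamine complex are taken as purchasable.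

**Step 1**
Reactants: 1 veratrole (1,2-dimethoxybenzene); 2 4-bromo-2,6-dimethoxybenzaldehyde
Product: 4 (4-bromo-2,6-dimethoxyphenyl)(2,3-dimethoxyphenyl)methanol, via 2,3-dimethoxyphenyllithium 3 (not isolated)
Conditions: 1 (1.3 equiv), n-BuLi (1.2 equiv), TMEDA, Et2O, 0 °C → rt; then 2 in THF, −78 → 0 °C; H2O
Reagents that add atoms: none
Why: Directed ortho-metalation of veratrole gives the 3-lithio species, and its 1,2-addition to the aldehyde at −78 °C should outrun lithium–bromine exchange because veratrole in excess leaves no n-BuLi behind.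

**Step 2**
Reactants: 4 (4-bromo-2,6-dimethoxyphenyl)(2,3-dimethoxyphenyl)methanol
Product: 5 5-bromo-2-(2,3-dimethoxybenzyl)-1,3-dimethoxybenzene
Conditions: Et3SiH (3 equiv), TFA (5 equiv), CH2Cl2, 0 °C
Reagents that add atoms: none
Why: Ionic hydrogenation, in which TFA ionises the carbinol to a benzhydryl cation stabilised by three ortho methoxy groups and Et3SiH delivers hydride; methyl ethers and the aryl bromide are inert, which is why the acid-labile MOM groups are installed only afterwards.

**Step 3**
Reactants: 5 5-bromo-2-(2,3-dimethoxybenzyl)-1,3-dimethoxybenzene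
Product: 6 5-bromo-2-(2,3-dihydroxybenzyl)benzene-1,3-diol
Conditions: BBr3 (6 equiv), CH2Cl2, −78 °C → rt; then H2O
Reagents that add atoms: none
Why: Lewis-acid ether cleavage, in which BBr3 complexes each aryl methyl ether and bromide attacks the methyl group; the aryl bromide and the diarylmethane are untouched.

**Step 4**
Reactants: 6 5-bromo-2-(2,3-dihydroxybenzyl)benzene-1,3-diol
Product: 7 5-bromo-2-[2,3-bis(methoxymethoxy)benzyl]-1,3-bis(methoxymethoxy)benzene
Conditions: NaH (5 equiv), MOMCl (5 equiv), DMF, 0 °C → rt
Reagents that add atoms: chloromethyl methyl ether, COCCl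
Why: Williamson-type O-alkylation of the four phenoxides with a reactive α-chloro ether, with NaH in DMF chosen so that the two hindered phenols flanking the benzyl group are also alkylated.

**Step 5**
Reactants: 7 5-bromo-2-[2,3-bis(methoxymethoxy)benzyl]-1,3-bis(methoxymethoxy)benzene
Product: 8 1-bromo-2-iodo-4-[2,3-bis(methoxymethoxy)benzyl]-3,5-bis(methoxymethoxy)benzene
Conditions: NIS (1.05 equiv), DMF, 0 °C → rt, dark
Reagents that add atoms: N-iodosuccinimide, O=C1CCC(=O)N1I
Why: Electrophilic aromatic iodination, in which the two free positions of ring A are equivalent by symmetry and each is ortho to one and para to the other MOM-oxy group, whereas every free position of the catechol ring is conjugated to one oxygen only, so one equivalent of acid-free NIS should iodinate ring A once, next to bromine.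

**Step 6**
Reactants: 9 (R)-styrene oxide; 10 lithium acetylide–ethylenediamine complex
Product: 11 (S)-1-phenylbut-3-yn-1-ol
Conditions: DMSO, rt; then H2O
Reagents that add atoms: none
Why: SN2 epoxide opening, in which the acetylide, with no Lewis acid present, attacks the unsubstituted CH2 terminus and leaves the benzylic C–O bond intact, so the configuration is retained and the descriptor changes from R to S only through the CIP priorities.

**Step 7**
Reactants: 11 (S)-1-phenylbut-3-yn-1-ol
Product: 12 (S)-tert-butyldimethyl[(1-phenylbut-3-yn-1-yl)oxy]silane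
Conditions: TBSCl, imidazole, DMF, rt
Reagents that add atoms: tert-butyldimethylsilyl chloride, CC(C)(C)[Si](C)(C)Cl
Why: Standard silylation of a secondary alcohol, which keeps the hydroxyl from consuming the aluminium hydride and from interfering in the cross-coupling.

**Step 8**
Reactants: 12 (S)-tert-butyldimethyl[(1-phenylbut-3-yn-1-yl)oxy]silane
Product: 14 (S)-tert-butyldimethyl{[1-phenyl-3-(4,4,5,5-tetramethyl-1,3,2-dioxaborolan-2-yl)but-3-en-1-yl]oxy}silane, via vinylalane 13 (not isolated)
Conditions: NiCl2(dppp) (3 mol%), iBu2AlH (1.3 equiv), THF, rt; then MeOBpin (3 equiv), 0 °C → rt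
Reagents that add atoms: 2-methoxy-4,4,5,5-tetramethyl-1,3,2-dioxaborolane, COB1OC(C)(C)C(C)(C)O1
Why: Nickel-catalysed α-selective hydroalumination of a terminal alkyne, in which the bisphosphine complex places aluminium on the internal carbon, followed by aluminium-to-boron transmetalation with the methoxyborane at the same carbon; the silyl ether is inert.

**Step 9**
Reactants: 8 1-bromo-2-iodo-4-[2,3-bis(methoxymethoxy)benzyl]-3,5-bis(methoxymethoxy)benzene; 14 the internal alkenylboronate
Product: 15 (S)-{[3-{2-bromo-5-[2,3-bis(methoxymethoxy)benzyl]-4,6-bis(methoxymethoxy)phenyl}-1-phenylbut-3-en-1-yl]oxy}(tert-butyl)dimethylsilane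
Conditions: 14 (1.1 equiv), PdCl2(dppf) (5 mol%), K3PO4 (3 equiv), 1,4-dioxane/H2O, 70 °C
Reagents that add atoms: none
Why: Suzuki–Miyaura coupling, in which zerovalent palladium inserts into the C–I bond far faster than into the neighbouring C–Br bond, so the alkenyl group should join C4a while the bromide needed for ring closure is kept.

**Step 10**
Reactants: 15 the silyl ether from step 9
Product: 16 (1S)-3-{2-bromo-5-[2,3-bis(methoxymethoxy)benzyl]-4,6-bis(methoxymethoxy)phenyl}-1-phenylbut-3-en-1-ol
Conditions: Bu4NF (1.5 equiv), THF, 0 °C → rt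
Reagents that add atoms: none
Why: Fluoride-mediated desilylation, which leaves MOM acetals, aryl bromide, alkene and the carbinol configuration unchanged.

**Step 11**
Reactants: 16 (1S)-3-{2-bromo-5-[2,3-bis(methoxymethoxy)benzyl]-4,6-bis(methoxymethoxy)phenyl}-1-phenylbut-3-en-1-ol
Product: 17 (2S)-6-[2,3-bis(methoxymethoxy)benzyl]-5,7-bis(methoxymethoxy)-4-methylene-2-phenylchromane
Conditions: Pd(OAc)2 (5 mol%), 2-(di-tert-butylphosphino)-1,1'-binaphthyl (6 mol%), Cs2CO3 (1.5 equiv), toluene, 80 °C
Reagents that add atoms: none
Why: Zerovalent palladium, formed from Pd(OAc)2 and the bulky di-tert-butylbiarylphosphine, inserts into the C8a–Br bond, Cs2CO3 deprotonates the palladium-bound C2 hydroxyl to give a seven-membered aryl palladium alkoxide, and C–O reductive elimination forms O1–C8a and returns zerovalent palladium. The closest known reaction type is the Buchwald–Hartwig-type intramolecular etherification of aryl bromides with secondary alcohols, which gives chromans from enantioenriched alcohols without loss of configuration. Ring C closes as a six-membered ring by reductive elimination from the seven-membered oxapalladacycle, formally a 6-exo attack of the alkoxide oxygen on the ipso carbon C8a. No stereocentre is created; C2 keeps the (S) configuration set by (R)-styrene oxide because none of its four bonds takes part. The step needs C–O reductive elimination to outrun β-hydride elimination from the benzylic alkoxide and an aryl-to-vinyl 1,4-palladium shift, which the hindered electron-rich ligand and the favourable six-ring closure should secure. The substrate helps further: the alkene is bonded directly to C4a, so a Heck insertion would need a three- or four-membered ring, and with C4 as a methylene and not a carbonyl the carbonate base finds no retro-aldol or dehydration path.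

**Step 12**
Reactants: 17 (2S)-6-[2,3-bis(methoxymethoxy)benzyl]-5,7-bis(methoxymethoxy)-4-methylene-2-phenylchromane
Product: 19 (2S)-6-[2,3-bis(methoxymethoxy)benzyl]-5,7-bis(methoxymethoxy)-2-phenylchroman-4-one, via C4 diol 18 (not isolated)
Conditions: OsO4 (2 mol%), NaIO4 (4 equiv), 2,6-lutidine (2 equiv), 1,4-dioxane/H2O (3:1), rt
Reagents that add atoms: osmium tetroxide, O=[Os](=O)(=O)=O; sodium periodate, [Na+].[O-]I(=O)(=O)=O
Why: Lemieux–Johnson oxidation, in which OsO4 dihydroxylates the electron-rich 1,1-disubstituted alkene and periodate both re-oxidises osmium and cleaves the diol to the aryl ketone; the lutidine-buffered medium spares the MOM acetals and gives C2 no enolisation-driven ring-opening path.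

**Step 13**
Reactants: 19 (2S)-6-[2,3-bis(methoxymethoxy)benzyl]-5,7-bis(methoxymethoxy)-2-phenylchroman-4-one
Product: 20 (2S)-6-(2,3-dihydroxybenzyl)-5,7-dihydroxy-2-phenylchroman-4-one (CNP0348560.1)
Conditions: HCl (aq. 3 M), MeOH, 45 °C
Reagents that add atoms: none
Why: Acid-catalysed acetal exchange of the four MOM ethers with methanol, run warm but not hot so that reversible oxa-Michael ring opening, which would racemise C2 and could move the benzyl group from C6 to C8, should not set in.

**Compound list**
1 | veratrole (1,2-dimethoxybenzene) | COc1ccccc1OC | starting material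
2 | 4-bromo-2,6-dimethoxybenzaldehyde | COc1cc(Br)cc(OC)c1C=O | starting material
3 | 2,3-dimethoxyphenyllithium | [Li]c1cccc(OC)c1OC | intermediate
4 | (4-bromo-2,6-dimethoxyphenyl)(2,3-dimethoxyphenyl)methanol (racemic) | COc1cc(Br)cc(OC)c1C(O)c1cccc(OC)c1OC | intermediate
5 | 5-bromo-2-(2,3-dimethoxybenzyl)-1,3-dimethoxybenzene | COc1cc(Br)cc(OC)c1Cc1cccc(OC)c1OC | intermediate
6 | 5-bromo-2-(2,3-dihydroxybenzyl)benzene-1,3-diol | Oc1cc(Br)cc(O)c1Cc1cccc(O)c1O | intermediate
7 | 5-bromo-2-[2,3-bis(methoxymethoxy)benzyl]-1,3-bis(methoxymethoxy)benzene | COCOc1cc(Br)cc(OCOC)c1Cc1cccc(OCOC)c1OCOC | intermediate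
8 | 1-bromo-2-iodo-4-[2,3-bis(methoxymethoxy)benzyl]-3,5-bis(methoxymethoxy)benzene | COCOc1cc(Br)c(I)c(OCOC)c1Cc1cccc(OCOC)c1OCOC | intermediate
9 | (R)-styrene oxide | C1[C@H](O1)c1ccccc1 | starting material
10 | lithium acetylide–ethylenediamine complex | [Li+].[C-]#C.NCCN | starting material
11 | (S)-1-phenylbut-3-yn-1-ol | C#CC[C@H](O)c1ccccc1 | intermediate
12 | (S)-tert-butyldimethyl[(1-phenylbut-3-yn-1-yl)oxy]silane | C#CC[C@H](O[Si](C)(C)C(C)(C)C)c1ccccc1 | intermediate
13 | diisobutyl{(4S)-4-[(tert-butyldimethylsilyl)oxy]-4-phenylbut-1-en-2-yl}aluminium | C=C([Al](CC(C)C)CC(C)C)C[C@H](O[Si](C)(C)C(C)(C)C)c1ccccc1 | intermediate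
14 | (S)-tert-butyldimethyl{[1-phenyl-3-(4,4,5,5-tetramethyl-1,3,2-dioxaborolan-2-yl)but-3-en-1-yl]oxy}silane | C=C(B1OC(C)(C)C(C)(C)O1)C[C@H](O[Si](C)(C)C(C)(C)C)c1ccccc1 | intermediate
15 | (S)-{[3-{2-bromo-5-[2,3-bis(methoxymethoxy)benzyl]-4,6-bis(methoxymethoxy)phenyl}-1-phenylbut-3-en-1-yl]oxy}(tert-butyl)dimethylsilane | C=C(C[C@H](O[Si](C)(C)C(C)(C)C)c1ccccc1)c1c(Br)cc(OCOC)c(Cc2cccc(OCOC)c2OCOC)c1OCOC | intermediate
16 | (1S)-3-{2-bromo-5-[2,3-bis(methoxymethoxy)benzyl]-4,6-bis(methoxymethoxy)phenyl}-1-phenylbut-3-en-1-ol | C=C(C[C@H](O)c1ccccc1)c1c(Br)cc(OCOC)c(Cc2cccc(OCOC)c2OCOC)c1OCOC | intermediate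
17 | (2S)-6-[2,3-bis(methoxymethoxy)benzyl]-5,7-bis(methoxymethoxy)-4-methylene-2-phenylchromane | C=C1C[C@@H](c2ccccc2)Oc2cc(OCOC)c(Cc3cccc(OCOC)c3OCOC)c(OCOC)c21 | intermediate
18 | (2S)-6-[2,3-bis(methoxymethoxy)benzyl]-4-(hydroxymethyl)-5,7-bis(methoxymethoxy)-2-phenylchroman-4-ol (both C4 epimers) | OCC1(O)C[C@@H](c2ccccc2)Oc2cc(OCOC)c(Cc3cccc(OCOC)c3OCOC)c(OCOC)c21 | intermediate
19 | (2S)-6-[2,3-bis(methoxymethoxy)benzyl]-5,7-bis(methoxymethoxy)-2-phenylchroman-4-one | O=C1C[C@@H](c2ccccc2)Oc2cc(OCOC)c(Cc3cccc(OCOC)c3OCOC)c(OCOC)c21 | intermediate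
20 | (2S)-6-(2,3-dihydroxybenzyl)-5,7-dihydroxy-2-phenylchroman-4-one | O=C1C[C@@H](c2ccccc2)Oc2cc(O)c(Cc3cccc(O)c3O)c(O)c21 | target

**Step count and risks**
Total steps: 13. Longest linear sequence: 10 steps (steps 1–5 and 9–13); the side-chain branch (steps 6–8) joins at step 9.

Step 11. The palladium alkoxide may undergo β-hydride elimination at the benzylic C–H, which would give hydrodebromination and a ketone instead of ring closure, or oxidative addition may be slow next to the ortho alkene. The fallback sets out from 16 and moves the same O1–C8a closure to copper, whose alkoxides do not readily eliminate hydride. Copper-catalysed aromatic Finkelstein exchange (CuI, NaI, trans-N,N'-dimethylcyclohexane-1,2-diamine, 1,4-dioxane, 110 °C) should convert 16 into (1S)-3-{5-[2,3-bis(methoxymethoxy)benzyl]-2-iodo-4,6-bis(methoxymethoxy)phenyl}-1-phenylbut-3-en-1-ol F1. An Ullmann-type intramolecular etherification (CuI, 3,4,7,8-tetramethyl-1,10-phenanthroline, Cs2CO3, toluene, 90 °C) should then close ring C with the carbinol carbon again uninvolved, coming back to the route at 17.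

Step 9. Transmetalation of the α-branched boronate onto a doubly ortho-substituted arylpalladium may be slow, so that protodeboronation or oxidative addition into the C–Br bond and a second coupling compete. The fallback sets out from 8 and reverses the polarity. Iodine–magnesium exchange with iPrMgCl·LiCl in THF at −40 °C, selective for iodide, should give {6-bromo-3-[2,3-bis(methoxymethoxy)benzyl]-2,4-bis(methoxymethoxy)phenyl}magnesium chloride F2, which ZnCl2 converts into the corresponding arylzinc chloride F3. Negishi coupling of F3 at room temperature (Pd(PPh3)4, THF) with (S)-[(3-bromo-1-phenylbut-3-en-1-yl)oxy](tert-butyl)dimethylsilane F4, obtained by quenching vinylalane 13 with N-bromosuccinimide, should form the same C4–C4a bond. The route is rejoined at 15.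

Step 8. The hydroalumination may lose α-selectivity, the terminal C–H may be metalated to an alkynylalane, or the transfer from aluminium to boron may stall and leave the protonated alkene after work-up. The fallback sets out from 12 and installs the internal handle by haloboration. Syn-bromoboration with B-bromo-9-borabicyclo[3.3.1]nonane (CH2Cl2, 0 °C) should give 9-{(1Z,4S)-2-bromo-4-[(tert-butyldimethylsilyl)oxy]-4-phenylbut-1-en-1-yl}-9-borabicyclo[3.3.1]nonane F5, and protonolysis of its C–B bond with acetic acid gives the bromoalkene F4. Miyaura borylation of F4 (B2pin2, PdCl2(PPh3)2, PPh3, KOPh, toluene, 50 °C) should then deliver the boronate, coming back to the route at 14.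

**Further compounds**
F1 | step 11 | (1S)-3-{5-[2,3-bis(methoxymethoxy)benzyl]-2-iodo-4,6-bis(methoxymethoxy)phenyl}-1-phenylbut-3-en-1-ol | C=C(C[C@H](O)c1ccccc1)c1c(I)cc(OCOC)c(Cc2cccc(OCOC)c2OCOC)c1OCOC
F2 | step 9 | {6-bromo-3-[2,3-bis(methoxymethoxy)benzyl]-2,4-bis(methoxymethoxy)phenyl}magnesium chloride | COCOc1cc(Br)c([Mg]Cl)c(OCOC)c1Cc1cccc(OCOC)c1OCOC
F3 | step 9 | {6-bromo-3-[2,3-bis(methoxymethoxy)benzyl]-2,4-bis(methoxymethoxy)phenyl}zinc chloride | COCOc1cc(Br)c([Zn]Cl)c(OCOC)c1Cc1cccc(OCOC)c1OCOC
F4 | step 9 | (S)-[(3-bromo-1-phenylbut-3-en-1-yl)oxy](tert-butyl)dimethylsilane | C=C(Br)C[C@H](O[Si](C)(C)C(C)(C)C)c1ccccc1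
F5 | step 8 | 9-{(1Z,4S)-2-bromo-4-[(tert-butyldimethylsilyl)oxy]-4-phenylbut-1-en-1-yl}-9-borabicyclo[3.3.1]nonane | Br/C(C[C@H](O[Si](C)(C)C(C)(C)C)c1ccccc1)=C\B1C2CCCC1CCC2
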